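**Plan**

- Retrosynthesis: cut C12–C13 (chain to cyclohexenone ring, sp3–sp2 coupling), return the C11–C12 diene terminus to an ester at C11, then cut the O2–C3 bond of the 1,2-dioxane ring.
- Enabling feature: on C6 the ring arm C5–C4–C3–C2(CH3)–C1 and the chain arm C7–C8–C9–C10(CH3)–C11 are the same five-carbon unit. At the (E)-2-methyl-enoate level they are identical, so the dioxane precursor is an achiral hydroperoxide with two enantiotopic arms.
- Forward: ethyl acetate → symmetric bis-enoate tertiary alcohol → hydroperoxide at the not yet stereogenic C6 → desymmetrising 6-exo peroxy-Michael closure of the dioxane ring → the untouched enoate arm becomes a diene → hydroboration and Suzuki coupling attach the preformed cyclohexenone ring.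
- Stereochemistry: C2, C3 and C6 all arise in the key step (C3 from the chiral catalyst, C6 from arm selection in a chair, C2 from enolate protonation). The C9=C10 E geometry comes from a stabilised Wittig reaction.

Key step: step 4

Remark: numbering is C1 = ester carbon, C3 and C6 = ring carbons, O1 on C6, O2 on C3, C7–C12 = chain, C13–C18 = cyclohexenone ring. The sense of induction of the squaramide catalyst cannot be predicted with certainty, so the pseudoenantiomer (quinine- or quinidine-derived) that gives the 3S series is assumed to be the one used.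

**Step 1**
Reactants: 1 ethyl acetate; 2 but-3-en-1-ylmagnesium bromide (2.3 equiv)
Product: 3 5-methylnona-1,8-dien-5-ol
Conditions: THF, 0 °C → rt; aq. NH4Cl
Reagents that add atoms: none
Why: double Grignard addition to the ester (through the methyl ketone) should give the symmetric tertiary alcohol, which has no stereocentre.

**Step 2**
Reactants: 3 5-methylnona-1,8-dien-5-ol; 4 methyl 2-(triphenyl-λ5-phosphanylidene)propanoate (2.5 equiv)
Product: 6 dimethyl (2E,9E)-6-hydroxy-2,6,10-trimethylundeca-2,9-dienedioate, via hydroxy dialdehyde 5 (not isolated)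
Conditions: O3, CH2Cl2, −78 °C; Me2S, −78 °C → rt; then 4, 40 °C
Reagents that add atoms: ozone, [O-][O+]=O (its oxygen atoms are carried only by intermediate 5 and leave again in the Wittig stage)
Why: ozonolysis with reductive work-up cleaves both terminal alkenes, and the dialdehyde (in equilibrium with its lactol) is trapped in the same flask by a Wittig reaction whose stabilised, α-branched ylide should give the (E)-2-methyl enoate on both arms.

**Step 3**
Reactants: 6 dimethyl (2E,9E)-6-hydroxy-2,6,10-trimethylundeca-2,9-dienedioate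
Product: 7 dimethyl (2E,9E)-6-hydroperoxy-2,6,10-trimethylundeca-2,9-dienedioate
Conditions: 50% aq. H2O2 (excess), conc. H2SO4 (cat.), Et2O, 0 °C → rt
Reagents that add atoms: hydrogen peroxide, OO
Why: acid-promoted SN1 perhydrolysis of a tertiary alcohol is the classical route to tertiary hydroperoxides, ionisation costs no stereochemical information because C6 carries two identical arms, and the electron-poor enoates are inert to acidic H2O2.

**Step 4**
Reactants: 7 dimethyl (2E,9E)-6-hydroperoxy-2,6,10-trimethylundeca-2,9-dienedioate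
Product: 8 methyl (2R)-2-[(3S,6R)-6-[(3E)-5-methoxy-4-methyl-5-oxopent-3-en-1-yl]-6-methyl-1,2-dioxan-3-yl]propanoate
Conditions: 3-{[3,5-bis(trifluoromethyl)phenyl]amino}-4-{[(8α,9S)-6′-methoxycinchonan-9-yl]amino}cyclobut-3-ene-1,2-dione (20 mol %), toluene (0.05 M), 0 °C → rt
Reagents that add atoms: none
Why: Proposed new method: the quinuclidine nitrogen of the catalyst takes up the proton of the tertiary hydroperoxide (several pKa units more acidic than an alcohol) while the squaramide N–H bonds bind the carbonyl of one enoate arm, the α-nucleophilic peroxy oxygen O2 adds to C3 of that arm, and the ester enolate is then protonated at C2. The closest known reaction types are the racemic amine-promoted (Et2NH in CF3CH2OH) peroxy-Michael cyclisation of hydroperoxy enoates to 1,2-dioxanes and the enantioselective intramolecular oxa-Michael addition of alcohols to enoates under bifunctional base catalysis; new is their combination on a hydroperoxide at a prochiral centre. The 1,2-dioxane closes in the 6-exo-trig mode through a chair in which the acceptor on C3 is equatorial. C3 is set by the catalyst, which must deliver O2 to the Si face (3S); C6 becomes stereogenic only because one of its two enantiotopic arms enters the ring, and the arm that leaves the long chain equatorial and the methyl axial in that chair (6R) should be preferred; C2 is set by protonation of the enolate on its Si face, anti to the new C3–O bond in the conformer free of allylic strain, which from the (E)-enoate gives the 2,3-syn (2R) product. The step therefore needs enantioface selectivity at C3 (secured by the catalyst) and arm and protonation selectivity (secured by the substrate, the arm preference being expected to be modest); the stereoisomers that arise from imperfect arm or protonation selectivity are diastereomers of 8 and are removed by chromatography. No second cyclisation can follow because there is only one hydroperoxide.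

**Step 5**
Reactants: 8 (dioxane diester)
Product: 9 methyl (2R)-2-[(3S,6R)-6-[(3E)-5-hydroxy-4-methylpent-3-en-1-yl]-6-methyl-1,2-dioxan-3-yl]propanoate
Conditions: iBu2AlH (2.2 equiv), CH2Cl2, −78 °C; MeOH, then aq. KNaC4H4O6
Reagents that add atoms: none
Why: the electrophilic aluminium hydride should coordinate and reduce the more Lewis-basic conjugated ester to the allylic alcohol faster than the α,β-branched saturated ester, and dialkyl peroxides survive this hydride at −78 °C (chemoselective 1,2-reduction).

**Step 6**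
Reactants: 9 (allylic alcohol)
Product: 10 methyl (2R)-2-[(3S,6R)-6-methyl-6-[(3E)-4-methyl-5-oxopent-3-en-1-yl]-1,2-dioxan-3-yl]propanoate
Conditions: activated MnO2 (excess), CH2Cl2, rt
Reagents that add atoms: none
Why: MnO2 oxidises only allylic alcohols under neutral conditions, so the ester, the peroxide and the alkene geometry should be untouched.

**Step 7**
Reactants: 10 (enal)
Product: 11 methyl (2R)-2-[(3S,6R)-6-methyl-6-[(3E)-4-methylhexa-3,5-dien-1-yl]-1,2-dioxan-3-yl]propanoate
Conditions: Ph3PCH3Br (1.3 equiv), KN(SiMe3)2 (1.2 equiv), THF, 0 °C; then 10, −78 → 0 °C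
Reagents that add atoms: methyltriphenylphosphonium bromide, C[P+](c1ccccc1)(c1ccccc1)c1ccccc1.[Br-]
Why: Wittig methylenation of the aldehyde is faster than deprotonation of the ester at C2 at low temperature, and dialkyl peroxides tolerate phosphorus ylides.

**Step 8**
Reactants: 12 3-ethoxy-2-methylcyclohex-2-en-1-one
Product: 14 3-ethoxy-2,6,6-trimethylcyclohex-2-en-1-one, via monomethyl enone 13 (not isolated)
Conditions: LiN(iPr)2 (1.1 equiv), THF, −78 °C, MeI; then LiN(iPr)2 (1.2 equiv), −78 °C, MeI, → rt
Reagents that add atoms: iodomethane, CI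
Why: kinetic deprotonation of a vinylogous ester occurs at the α′ carbon C6, so two successive enolate alkylations should install the gem-dimethyl group there.

**Step 9**
Reactants: 14 3-ethoxy-2,6,6-trimethylcyclohex-2-en-1-one
Product: 16 2,6,6-trimethyl-3-oxocyclohex-1-en-1-yl trifluoromethanesulfonate, via dienyl triflate 15 (not isolated)
Conditions: LiN(iPr)2 (1.15 equiv), THF, −78 °C; PhNTf2, −78 → 0 °C; then 1 M aq. HCl, THF, rt
Reagents that add atoms: N-phenylbis(trifluoromethanesulfonimide), O=S(=O)(N(c1ccccc1)S(=O)(=O)C(F)(F)F)C(F)(F)F; water, O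
Why: with the α′ position blocked, the base removes a γ-hydrogen at C4 to give the extended dienolate, O-sulfonylation gives the dienyl triflate, and dilute acid hydrolyses only the enol ether, which places the triflate on the carbon next to the gem-dimethyl group (the regioisomer not reliably available by direct triflation of the 1,3-dione).

**Step 10**
Reactants: 11 (diene ester); 16 2,6,6-trimethyl-3-oxocyclohex-1-en-1-yl trifluoromethanesulfonate
Product: 18 methyl (2R)-2-[(3S,6R)-6-methyl-6-[(3E)-4-methyl-6-(2,6,6-trimethyl-3-oxocyclohex-1-en-1-yl)hex-3-en-1-yl]-1,2-dioxan-3-yl]propanoate, via alkylborane 17 (not isolated)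
Conditions: 9-BBN-H (0.5 M in THF, 1.3 equiv), 0 °C → rt; 3 M aq. K3PO4; then 16, PdCl2(dppf) (5 mol %), AsPh3 (10 mol %), DMF, rt
Reagents that add atoms: 9-borabicyclo[3.3.1]nonane, B1C2CCCC1CCC2 (adds hydrogen at C11; its boron framework is present only in intermediate 17)
Why: 9-BBN should add to the terminal CH2 of the diene far faster than to the trisubstituted alkene, and the B-alkyl Suzuki–Miyaura coupling with the β-triflyloxy enone forms C12–C13 at room temperature under mild base, conditions of zerovalent palladium catalysis that dialkyl peroxides are known to survive.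

**Compound list**

1 | ethyl acetate | CCOC(C)=O | starting material
2 | but-3-en-1-ylmagnesium bromide | C=CCC[Mg]Br | starting material
3 | 5-methylnona-1,8-dien-5-ol | C=CCCC(C)(O)CCC=C | intermediate
4 | methyl 2-(triphenyl-λ5-phosphanylidene)propanoate | COC(=O)C(C)=P(c1ccccc1)(c1ccccc1)c1ccccc1 | starting material
5 | 4-hydroxy-4-methylheptanedial (in equilibrium with its lactol; not isolated) | O=CCCC(C)(O)CCC=O | intermediate
6 | dimethyl (2E,9E)-6-hydroxy-2,6,10-trimethylundeca-2,9-dienedioate | COC(=O)/C(C)=C/CCC(C)(O)CC/C=C(\C)C(=O)OC | intermediate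
7 | dimethyl (2E,9E)-6-hydroperoxy-2,6,10-trimethylundeca-2,9-dienedioate | COC(=O)/C(C)=C/CCC(C)(OO)CC/C=C(\C)C(=O)OC | intermediate
8 | methyl (2R)-2-[(3S,6R)-6-[(3E)-5-methoxy-4-methyl-5-oxopent-3-en-1-yl]-6-methyl-1,2-dioxan-3-yl]propanoate | COC(=O)[C@H](C)[C@@H]1CC[C@@](C)(CC/C=C(\C)C(=O)OC)OO1 | intermediate
9 | methyl (2R)-2-[(3S,6R)-6-[(3E)-5-hydroxy-4-methylpent-3-en-1-yl]-6-methyl-1,2-dioxan-3-yl]propanoate | COC(=O)[C@H](C)[C@@H]1CC[C@@](C)(CC/C=C(\C)CO)OO1 | intermediate
10 | methyl (2R)-2-[(3S,6R)-6-methyl-6-[(3E)-4-methyl-5-oxopent-3-en-1-yl]-1,2-dioxan-3-yl]propanoate | COC(=O)[C@H](C)[C@@H]1CC[C@@](C)(CC/C=C(\C)C=O)OO1 | intermediate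
11 | methyl (2R)-2-[(3S,6R)-6-methyl-6-[(3E)-4-methylhexa-3,5-dien-1-yl]-1,2-dioxan-3-yl]propanoate | COC(=O)[C@H](C)[C@@H]1CC[C@@](C)(CC/C=C(\C)C=C)OO1 | intermediate
12 | 3-ethoxy-2-methylcyclohex-2-en-1-one | CCOC1=C(C)C(=O)CCC1 | starting material
13 | 3-ethoxy-2,6-dimethylcyclohex-2-en-1-one (racemic; not isolated) | CCOC1=C(C)C(=O)C(C)CC1 | intermediate
14 | 3-ethoxy-2,6,6-trimethylcyclohex-2-en-1-one | CCOC1=C(C)C(=O)C(C)(C)CC1 | intermediate
15 | 3-ethoxy-2,6,6-trimethylcyclohexa-1,3-dien-1-yl trifluoromethanesulfonate (not isolated) | CCOC1=CCC(C)(C)C(OS(=O)(=O)C(F)(F)F)=C1C | intermediate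
16 | 2,6,6-trimethyl-3-oxocyclohex-1-en-1-yl trifluoromethanesulfonate | CC1=C(OS(=O)(=O)C(F)(F)F)C(C)(C)CCC1=O | intermediate
17 | methyl (2R)-2-[(3S,6R)-6-[(3E)-6-(9-borabicyclo[3.3.1]nonan-9-yl)-4-methylhex-3-en-1-yl]-6-methyl-1,2-dioxan-3-yl]propanoate (not isolated) | COC(=O)[C@H](C)[C@@H]1CC[C@@](C)(CC/C=C(\C)CCB2C3CCCC2CCC3)OO1 | intermediate
18 | methyl (2R)-2-[(3S,6R)-6-methyl-6-[(3E)-4-methyl-6-(2,6,6-trimethyl-3-oxocyclohex-1-en-1-yl)hex-3-en-1-yl]-1,2-dioxan-3-yl]propanoate | COC(=O)[C@H](C)[C@@H]1CC[C@@](C)(CC/C=C(\C)CCC2=C(C)C(=O)CCC2(C)C)OO1 | target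

**Step count and risks**

Total steps: 10. Longest linear sequence: 8 (steps 1–7 and 10).

Steps most likely to fail:

1. Step 4 (Proposed new method). What may go wrong: slow turnover of the weak chiral base on the α-branched enoate, poor enantioface or arm selectivity, protonation at C2 from the wrong face, or collapse of the peroxy enolate to an epoxide with loss of the O–O bond. Fallback with known chemistry: setting out from 7, the cyclisation is run under the established racemic conditions (Et2NH, CF3CH2OH, rt). The 2,3-syn-3,6-trans diastereomer is then obtained as the racemate, that is 8 together with its mirror image methyl (2S)-2-[(3R,6S)-6-[(3E)-5-methoxy-4-methyl-5-oxopent-3-en-1-yl]-6-methyl-1,2-dioxan-3-yl]propanoate F1. After removal of the other diastereomers on silica gel, the enantiomers are separated by preparative HPLC on a cellulose tris(3,5-dimethylphenylcarbamate) phase, and the route is rejoined at 8.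

2. Step 5. What may go wrong: loss of chemoselectivity between the two esters, with partial reduction of the saturated ester. Fallback: setting out from 8, both esters are reduced with excess iBu2AlH (−78 → −20 °C) to the diol (2S)-2-[(3S,6R)-6-[(3E)-5-hydroxy-4-methylpent-3-en-1-yl]-6-methyl-1,2-dioxan-3-yl]propan-1-ol F2. MnO2 then oxidises only the allylic hydroxyl to the hydroxy enal (2S)-2-[(3S,6R)-6-methyl-6-[(3E)-4-methyl-5-oxopent-3-en-1-yl]-1,2-dioxan-3-yl]propan-1-ol F3, and Wittig methylenation gives the dienol (2S)-2-[(3S,6R)-6-methyl-6-[(3E)-4-methylhexa-3,5-dien-1-yl]-1,2-dioxan-3-yl]propan-1-ol F4. The remaining primary alcohol is oxidised (TEMPO/PhI(OAc)2, then NaClO2/NaH2PO4/2-methylbut-2-ene) to (2R)-2-[(3S,6R)-6-methyl-6-[(3E)-4-methylhexa-3,5-dien-1-yl]-1,2-dioxan-3-yl]propanoic acid F5, and Me3SiCHN2 in MeOH–toluene returns the route at 11.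

3. Step 10. What may go wrong: reduction of the O–O bond by the dialkylborane, or unselective hydroboration of the diene. Fallback without a boron hydride: setting out from 9, MsCl/Et3N then LiBr gives the allylic bromide methyl (2R)-2-[(3S,6R)-6-[(3E)-5-bromo-4-methylpent-3-en-1-yl]-6-methyl-1,2-dioxan-3-yl]propanoate F6. Deborylative alkylation with bis(pinacolato)borylmethane and NaOtBu in THF gives the homoallylic boronate methyl (2R)-2-[(3S,6R)-6-methyl-6-[(3E)-4-methyl-6-(4,4,5,5-tetramethyl-1,3,2-dioxaborolan-2-yl)hex-3-en-1-yl]-1,2-dioxan-3-yl]propanoate F7. F7 is coupled with 16 (Pd(OAc)2, 2-dicyclohexylphosphino-2′,6′-diisopropoxybiphenyl, K3PO4, toluene–water, 60 °C), which rejoins the route at 18 and bypasses steps 6 and 7.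

**Further compounds**

F1 | step 4 | methyl (2S)-2-[(3R,6S)-6-[(3E)-5-methoxy-4-methyl-5-oxopent-3-en-1-yl]-6-methyl-1,2-dioxan-3-yl]propanoate (enantiomer of 8) | COC(=O)[C@@H](C)[C@H]1CC[C@](C)(CC/C=C(\C)C(=O)OC)OO1
F2 | step 5 | (2S)-2-[(3S,6R)-6-[(3E)-5-hydroxy-4-methylpent-3-en-1-yl]-6-methyl-1,2-dioxan-3-yl]propan-1-ol | OC[C@H](C)[C@@H]1CC[C@@](C)(CC/C=C(\C)CO)OO1
F3 | step 5 | (2S)-2-[(3S,6R)-6-methyl-6-[(3E)-4-methyl-5-oxopent-3-en-1-yl]-1,2-dioxan-3-yl]propan-1-ol | OC[C@H](C)[C@@H]1CC[C@@](C)(CC/C=C(\C)C=O)OO1
F4 | step 5 | (2S)-2-[(3S,6R)-6-methyl-6-[(3E)-4-methylhexa-3,5-dien-1-yl]-1,2-dioxan-3-yl]propan-1-ol | OC[C@H](C)[C@@H]1CC[C@@](C)(CC/C=C(\C)C=C)OO1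
F5 | step 5 | (2R)-2-[(3S,6R)-6-methyl-6-[(3E)-4-methylhexa-3,5-dien-1-yl]-1,2-dioxan-3-yl]propanoic acid | OC(=O)[C@H](C)[C@@H]1CC[C@@](C)(CC/C=C(\C)C=C)OO1
F6 | step 10 | methyl (2R)-2-[(3S,6R)-6-[(3E)-5-bromo-4-methylpent-3-en-1-yl]-6-methyl-1,2-dioxan-3-yl]propanoate | COC(=O)[C@H](C)[C@@H]1CC[C@@](C)(CC/C=C(\C)CBr)OO1
F7 | step 10 | methyl (2R)-2-[(3S,6R)-6-methyl-6-[(3E)-4-methyl-6-(4,4,5,5-tetramethyl-1,3,2-dioxaborolan-2-yl)hex-3-en-1-yl]-1,2-dioxan-3-yl]propanoate | COC(=O)[C@H](C)[C@@H]1CC[C@@](C)(CC/C=C(\C)CCB2OC(C)(C)C(C)(C)O2)OO1
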